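Take the closed, stirred vessel and count everything in it as a fraction of its charge.

- dawn: substrate 0.38 M; reagent 0.76 M; free catalyst 19 mM; run made earlier
- flask: substrate 0.38 M; reagent 0.760 M; free catalyst 38 mM

dawn run (percent of the substrate charged)

| time / min | target / % | substrate / % |
|---|---|---|
| 0.667 | 0.2 | 99.5 |
| 1.00 | 0 | 99.1 |
| 1.50 | 0.9 | 97.8 |
| 2.50 | 2.2 | 97.9 |
| 5.00 | 3.3 | 95.0 |
| 8.00 | 5.4 | 91.8 |

(standard deviation of a reading: 0.5 percentage points)

1. apparent order in reagent when 50% of the substrate are converted (percent change of the rate of making target for one percent more reagent charged)
2. factor on the rate of making target when 50% of the substrate are converted if free catalyst is charged twice over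

- no earlier run changes the charge of free catalyst; that part of a forecast is a guess
- no earlier run changes the charge of reagent; that part of a forecast is a guess

Start from the last dawn reading, at 8.00 min, where 91.8% of the substrate is left. Assume that the substrate fraction decays exponentially, at a pace proportional to the catalyst charged. Scale the logarithm of that fraction to this flask's catalyst charge, and half of the substrate is gone at 32.4 min, with the catalyst taken as free throughout.

That last assumption is the weak link, so test it. At the same reading target stands at 5.4%, which leaves a gap of 2.8 percentage points against a scatter of 0.5 points. Reckoned against the catalyst charged, that gap reads 56.0%. Call this the held share, the part of the catalyst charge sitting with substrate on it.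

Now reforge the time. Take the free part in the dawn run as falling steadily from the whole charge to what the held share leaves, so the dawn pace was earned on an average free share of 72.0%. Suppose this flask holds the same share from the start, leaving 44.0% free. Scaling by those two shares gives 53.0 min, the time I commit to.

If the gap is held catalyst, it cannot pass 10.0% of the substrate charge in this flask. A held share that stays the same when the charge is doubled gives a doubling factor of 2; that is my own guess, because no run here varies the charge. The forecast gives 1.1 for the order in reagent and 1.8 for the doubling factor, and says “both answers rest on priors”.

The flask gives an order in reagent of 3.0 and a doubling factor of 14.7, both above the forecast.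

    catalyst intermediate B ⇌ free catalyst + target (K = 19.0 M, k = 0.0743 /s)
    reagent + catalyst intermediate A → catalyst intermediate B (k = 0.0279 /M/s)
    2 reagent → homo dimer (k = 0.00257 /M/s)
    substrate + free catalyst → catalyst intermediate A (k = 0.0110 /M/s)

The moment asked about comes at 74.4 min, later than the 53.0 min reckoned, and at 25.0 min this flask has 9.9% of its reagent left. Put the held share to use once more on this flask at 250 min: substrate at 47.8% and target at 42.2% leave a gap worth >99.9% of the catalyst charged, and catalyst intermediate A, the resting state, stands at >99.9% with reagent at 0%.

The numbers in the tables come from a simulation on assumed constants; scatter was added.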